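The numbers in the tables stem from a simulated flask with made-up constants, and the scatter is random.

**The pitfall.** Millimolar product misleads when charges differ: alder ended on 125.4 mM against 83.6 mM in elm, yet alder had turned the smaller share of its starting material, 41.8% against 55.7%.

| flask | starting material | coupling partner | product | time |
|---|---|---|---|---|
| elm | 150 mM | 450 mM |  |  |
| oak | 150 mM | 1400 mM |  |  |
| alder | 300 mM | 450 mM |  |  |
| maple | 150 mM | 450 mM | 75.0 mM |  |
| cedar | 450 mM | 900 mM |  | 46 min |

| elm run: time / min | elm run: [product] / mM | oak run: time / min | oak run: [product] / mM | alder run: time / min | alder run: [product] / mM | maple run: time / min | maple run: [product] / mM |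
|---|---|---|---|---|---|---|---|
| 6.6 | 17.1 | 6.6 | 50.2 | 6.6 | 21.8 | 6.6 | 91.3 |
| 13 | 28.8 | 13 | 81.0 | 13 | 43.0 | 13 | 107.0 |
| 20 | 44.0 | 20 | 110.3 | 20 | 60.3 | 20 | 118.7 |
| 26 | 54.3 | 26 | 121.3 | 26 | 75.4 | 26 | 129.1 |
| 33 | 67.2 | 33 | 132.3 | 33 | 94.8 | 33 | 143.3 |
| 39 | 70.2 | 39 | 140.9 | 39 | 110.0 | 39 | 149.6 |
| 46 | 83.6 | 46 | 146.4 | 46 | 125.4 | 46 | 158.8 |

(standard deviation of a reading: 2 mM)

- reaction order in [coupling partner] at the outset, round the charge of the elm run, defined at two percent of the starting material turned into product
- reaction order in [starting material] at the outset, round the charge of the elm run, defined at two percent of the starting material turned into product (one fixed amount of product, the same in the runs compared)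
- product in the cedar run at 46 min, as a share of the starting material charged

- Overall: starting material + coupling partner -> product.
- Constant volume, constant temperature.
- A reading of a species includes what of it is bound.
- "The second partner" is coupling partner.
- An order is taken over about fifteen percent of the charge, up and down.

**A fair clock.** I therefore turned readings into a clock: the natural logarithm of starting material charged over starting material unturned, as on a pseudo-first-order plot. Elm's clock stood at 0.815 at 46 min. Maple, given product at the start, made 83.8 mM by then, so I took added product to change nothing. Oak's clock over elm's at the first reading was 3.37, which gave me an order in partner of 1.07.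

**The zero point.** With the partner charge held, first order in starting material would make alder's early product twice elm's, and zero order would make it equal to elm's. Summed over the readings up to 20 min, by when elm had turned 29.3%, alder's product was 1.39 times elm's, between the two, which gave me an order of 0.477 over that doubling.

**Two extremes.** Cedar has 2.00 times elm's partner, worth a factor of 2.10, and 3.00 times its starting material. At first order in starting material, cedar's clock would run at that factor and reach a share of 81.9%; at zero order cedar would make that factor times elm's 83.6 mM, a share of 39.0%. Between them, the pace of cedar, its clock over elm's at one time, came out at 1.18, so my own estimate, which carried that early order through to 46 min, was 61.8%.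

**The forecast.** The forecast gave 0.98 in partner, 0.46 in starting material and 58% for cedar, on the ground that “Doubling starting material raises the rate only about 1.3 times”. That share lies near elm's own at that time, and a little below my estimate.

**The result.** Cedar gave 64.4% at 46 min; the orders at the outset were 1.2 in partner and 0.58 in starting material, and tying up as idle substrate-reagent adduct moves the readings by 10 scatter units, root mean square.

    2 coupling partner ⇌ reagent dimer, settled at all times (5.720 /M)
    starting material + reagent dimer → product + coupling partner (0.9600 /M/min)
    starting material + coupling partner ⇌ idle substrate-reagent adduct, settled at all times (15.30 /M)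
    2 starting material ⇌ idle substrate dimer, settled at all times (95.80 /M)

Cedar's clock then stood at 1.03, a pace of 1.27, higher than my 1.18. Oak's pace of 3.37, divided into elm's 17.0 min for a quarter of its charge, gives 5.04 min, and oak reached that share at 5.02 min.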